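A one-step picture keeps every part of the charge in a species that can be read, and the flask, substrate fed for 3.0 min into a solution under held gas phase, does not.

| setting | Tuesday's | Monday's | flask |
|---|---|---|---|
| substrate | 0.074 M (fed, over 3.0 min) | 0.037 M (fed, over 3.0 min) | 0.074 M (fed, over 3.0 min) |
| gas phase | 22 mM (held) | 22 mM (held) | 22 mM (held) |
| remark | the very flask that is asked about, followed so far; the fed solution adds 0.20 times the starting volume | run made earlier; the fed solution adds 0.20 times the starting volume | the fed solution adds 0.20 times the starting volume |
| time |  |  | 30 min |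

| run | time / min | substrate / % | over-reacted product / % | target / % |
|---|---|---|---|---|
| Tuesday's | 0.667 | 11.2 | 3.2 | 7.0 |
| Tuesday's | 2.00 | 26.2 | 16.9 | 17.8 |
| Tuesday's | 3.00 | 36.1 | 27.8 | 27.1 |
| Tuesday's | 5.00 | 5.0 | 61.7 | 21.0 |
| Tuesday's | 6.00 | 0.1 | 85.3 | 7.4 |
| Tuesday's | 10.0 | 0 | 99.3 | 0 |
| Monday's | 2.00 | 10.9 | 39.1 | 14.4 |
| Monday's | 4.00 | 0.2 | 92.2 | 3.2 |
| Monday's | 6.00 | 0 | 100.6 | 0.3 |
| Monday's | 8.00 | 0 | 100.8 | 0 |
| Monday's | 10.0 | 0.7 | 99.9 | 0 |
| Monday's | 12.0 | 0.5 | 99.6 | 0.1 |

(scatter of a reading: 0.5 percentage points)

* at 30 min, what has stopped the reaction, if anything has (all of the substrate has reacted / it is still moving / forward and back rates have come level)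
* conversion of substrate at 30 min
* amount of over-reacted product at 30 min, in percent of the substrate charged

At 3.00 min, with the feed just ended, Tuesday's readings fall 9 percentage points short of the charge, and this shortfall, the charge less substrate, target and over-reacted product in one reading, is the small correction worth reckoning.

From above, over-reacted product is bounded by the charge, 100%. From below stands Tuesday's reading of 99.3% at 10.0 min, where the shortfall is 0.7 points at a scatter of 0.5 points per reading. At 6.00 min it read 7.2 points, so it fades with a half-life, as a reading, of about 1.19 min, and the 20.0 min still to run are far longer. The lower edge can therefore rise to what a finished flask keeps: Monday's flask, from 6.00 min to 12.0 min, reads no lower than 99.6%. My bracket is 99.6% to 100%, with the scatter of a reading on its lower edge.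

The forecast, with 99.8% over-reacted product, inside the bracket, and 100% conversion, answers that all of the substrate has reacted and holds that “the substrate is used up, not at an equilibrium”.

The flask gives 99.9% over-reacted product, also inside the bracket, and 100% conversion at 30.0 min, and its end is that all of the substrate has reacted: substrate, the limiting reagent, has 0% left.

    gas phase ⇌ dissolved gas, rate k1*(csat - [dissolved gas]) (kL = 0.0169 s⁻¹)
    substrate + dissolved gas → target (k = 14.3 M⁻¹ s⁻¹)
    dissolved gas + target → over-reacted product (k = 9.38 M⁻¹ s⁻¹)
    target → over-reaction product (k = 7.63 × 10⁻⁶ s⁻¹)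
    target ⇌ isomer of the product (K = 0.440, k = 0.00978 s⁻¹)

At 3.00 min isomer of the product stands at 9.10%, beside the shortfall of 9 points read at that time. In the neighbour flask, read at 80 min, the shortfall is 0.052 points, and over-reaction product stands at 0.0523%.

(The data are simulated from invented constants; the scatter is artificial.)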